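The data come from a simulation on assumed constants.

1. A closed, stirred flask has given three runs, and three vessels now take E at the same charge:

| flask | E | remark | time |
|---|---|---|---|
| Friday's | 2 M | run made earlier |  |
| Wednesday's | 1.3 M | run made earlier |  |
| Sunday's | 3 M | run made earlier |  |
| beta | 2.0 M | plug flow through a tube for 2.0 min, no back-mixing | 2.0 min |
| eta | 2.0 M | one stirred flow tank at steady state, fed with the mixture as stated, mean residence time 2.0 min |  |
| theta | 2.0 M | a closed flask charged with all of it at once and left for 2.0 min | 2.0 min |

- Friday's (time / s: L / %): 20.0: 36.4; 40.0: 37.4; 50.0: 37.9; 80.0: 38.9
- Wednesday's (time / s: L / %): 25.0: 41.8; 50.0: 44.6; 80.0: 44.4; 90.0: 43.5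
- Sunday's (time / s: L / %): 12.0: 28.9; 30.0: 33.0; 60.0: 33.7; 90.0: 34.3

(readings scatter by 0.5 percentage points)

- the stated concentrations are those of everything mixed, before any reaction; amounts are the same in each set-up
- the numbers in the tables scatter with a standard deviation of 0.5 percentage points
- the earlier runs were made in a closed, stirred flask

- the set-up with the highest amount of L at the outlet or at the end, in percent of the E put in ("none" if the first two lie within 2 percentage points) (beta / eta / theta / none)
- amount of L at the outlet or at the end, in percent of the E put in, beta
- amount of L at the outlet or at the end, in percent of the E put in, eta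
- amount of L at the outlet or at the end, in percent of the E put in, theta

2. In each run L climbs quickly and then nearly stops, and the reading on the plateau falls as the charge rises, from 44.6% at 1.3 M to 33.0% at 3 M. A yield that stops short and falls with the charge suggests a return step, with E giving L and an equal partner.

3. So take the plateau quotient Q, [L] squared over [E], with [E] the charge minus [L]; it is an apparent equilibrium constant. The quotient is 0.467 M on Wednesday's run, 0.463 M on Friday's and 0.488 M on Sunday's, at 50.0 s, 50.0 s and 30.0 s. As read, it stays nearly frozen while the yield moves, so carry the mean of the readings, 0.472 M.

4. My reckoning: at 2.0 M, Q gives a plateau of 38.2%. The mean residence time of the eta tank, 2.0 min, is longer than the 20.0 s of the first reading of Friday's run, which already lies close to its plateau, so eta should stand near that value. Beta and theta share one history and should tie; Friday's slow creep carries them to about 40.4%. The two highest, beta and theta, then tie, so the answer for best is "none".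

5. The forecast, which parts from this reckoning at the tank, gives 40.5% for beta, 40.5% for theta, 65% for eta and eta as best, holding for the tank that “E stays low at about 0.1 M”.

6. The flasks give 39.8% for beta, 39.8% for theta, 37.7% for eta, and best: none.

    E ⇌ L + G (K = 0.460 M, k = 0.0440 /s)
    E + G → Z (k = 0.00300 /M/s)

7. L stops short because L and G return to E: the run of beta without that return gives 93.9% against 39.8%. With G as the partner of L, Q applied to the end of beta, where E stands at 48.0% of the charge and [G] at 0.552 M, gives L as 41.0%, against 39.8% in beta.

8. A neighbour of beta charged with 1.2 M ends with E at 45.4% of its charge and [G] at 0.451 M, so Q gives L as 47.5%; that neighbour gives 46.1%.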